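**Assumptions.** (S)-(−)-Limonene of high ee is the only chiral input. Its stereocentre acts as a relay: it sets the quaternary centre, is then excised in step 8, and the carbinol centre is rebuilt under control of the centres it created. Azulene numbering is used for the bicyclic compounds (C3 = carbinol carbon, C3a/C8a = ring fusion, C4 = ester carbon). This route is designed on paper; none of it has been run.

## Retrosynthetic overview

1. Ferutinin ⇐ jaeschkeanadiol (selective acylation of the secondary OH) ⇐ β-hydroxy ketone (hydroxyl-directed 1,3-anti reduction).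
2. C3 carbinol ⇐ C3 ketone + isopropyl organocerium; the ketone comes from excising the limonene-derived isopropenyl group.
3. Cycloheptene ⇐ ring-closing metathesis (C6=C7) of an allyl/methallyl diene.
4. Quaternary C8a–C8 bond ⇐ anionic oxy-Cope [3,3] rearrangement of the allyl adduct of a cyclopentene carbaldehyde (key step).
5. Ring order: cyclopentene first (ozonolysis/aldol of limonene, step 2), then cycloheptene (RCM, step 6).

## Route

**Step 1**
Reactants: 1, (S)-(−)-limonene
Product: 2, (3S)-6-oxo-3-(prop-1-en-2-yl)heptanal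
Conditions: O3 (1.0 equiv), CH2Cl2/MeOH, −78 °C; then Me2S
Reagents that add atoms: ozone, [O-][O+]=O
Why: Ozonolysis is faster at the trisubstituted ring alkene than at the 1,1-disubstituted isopropenyl group, so controlled dosing cleaves the ring only; the stereocentre is untouched.

**Step 2**
Reactants: 2
Product: 3, (5R)-2-methyl-5-(prop-1-en-2-yl)cyclopent-1-ene-1-carbaldehyde
Conditions: piperidine, AcOH, benzene, reflux (Dean–Stark)
Reagents that add atoms: none
Why: Intramolecular aldol condensation via the aldehyde enamine onto the methyl ketone closes the cyclopentene; the stereocentre is not enolisable under these conditions.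

**Step 3**
Reactants: 3; 4, allylmagnesium bromide
Product: 5, (1S)-1-[(5R)-2-methyl-5-(prop-1-en-2-yl)cyclopent-1-en-1-yl]but-3-en-1-ol
Conditions: allylMgBr, Et2O, −78 °C; minor carbinol epimer removed by chromatography
Reagents that add atoms: allylmagnesium bromide, C=CC[Mg]Br
Why: 1,2-Grignard addition to the s-trans enal occurs on the face opposite the adjacent isopropenyl group, giving mainly the (1S) carbinol (expected about 4:1).

**Step 4 (key step)**
Reactants: 5
Product: 6, (1S,2R,5S)-2-methyl-2-(prop-2-en-1-yl)-5-(prop-1-en-2-yl)cyclopentane-1-carbaldehyde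
Conditions: KH, 18-crown-6, THF, 0 → 25 °C; then BHT or AcOH, −78 °C; crude used at once
Reagents that add atoms: none
Why: Anionic oxy-Cope [3,3] rearrangement through a chair with the carbinol H eclipsing the ring methyl (A1,3) delivers the allyl terminus to the face anti to isopropenyl, setting the quaternary centre. Kinetic protonation of the aldehyde enolate from the same open face puts CHO cis to the methyl (this is the less stable epimer, hence the cold quench).

**Step 5**
Reactants: 6; 7, 2-methylallylmagnesium chloride
Product: 8, 1-[(1S,2R,5S)-2-methyl-2-(prop-2-en-1-yl)-5-(prop-1-en-2-yl)cyclopentyl]-3-methylbut-3-en-1-ol (both carbinol epimers)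
Conditions: methallylMgCl, THF, −78 °C
Reagents that add atoms: 2-methylallylmagnesium chloride, CC(=C)C[Mg]Cl
Why: Fast Grignard addition traps the epimerisable aldehyde; the new carbinol centre is not relied upon and is reset in steps 10–11.

**Step 6**
Reactants: 8
Product: 9, (3S,3aS,8aR)-6,8a-dimethyl-3-(prop-1-en-2-yl)-1,2,3,3a,4,5,8,8a-octahydroazulen-4-ol (C4 epimers)
Conditions: Grubbs II (5 mol %), CH2Cl2 (5 mM), 40 °C
Reagents that add atoms: none
Why: Ring-closing metathesis of the trans-disposed allyl and methallyl arms gives the trans-fused trisubstituted cycloheptene; the isopropenyl group is trans to the allyl arm and cannot bridge.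

**Step 7**
Reactants: 9
Product: 10, (3aR,8aR)-6,8a-dimethyl-3-(propan-2-ylidene)-1,2,3,3a,4,5,8,8a-octahydroazulen-4-ol (C4 epimers)
Conditions: Co(salen-tBu,tBu)Cl (3 mol %), PhSiH3 (6 mol %), benzene, rt
Reagents that add atoms: none
Why: Cobalt-hydride HAT isomerisation acts on the 1,1-disubstituted alkene and stops at the tetrasubstituted isopropylidene, as in limonene → terpinolene; the ring alkene is a much poorer HAT acceptor.

**Step 8**
Reactants: 10
Product: 11, (3aS,8aR)-4-hydroxy-6,8a-dimethyl-2,3a,4,5,8,8a-hexahydroazulen-3(1H)-one (C4 epimers)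
Conditions: O3 (1.0 equiv), pyridine, CH2Cl2, −78 °C; then Me2S; used directly
Reagents that add atoms: ozone, [O-][O+]=O
Why: Ozonolysis of the more electron-rich exocyclic tetrasubstituted alkene (terpinolene → 4-methylcyclohex-3-enone is the analogy) releases acetone and leaves the C3 ketone; neutral cold conditions avoid epimerising C3a.

**Step 9**
Reactants: 11; 12, isopropylmagnesium chloride
Product: 13, (3R,3aS,8aR)-6,8a-dimethyl-3-(propan-2-yl)-1,2,3,3a,4,5,8,8a-octahydroazulene-3,4-diol (C4 epimers)
Conditions: iPrMgCl (3 equiv), anhydrous CeCl3, THF, −78 → 0 °C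
Reagents that add atoms: isopropylmagnesium chloride, CC(C)[Mg]Cl
Why: The organocerium reagent suppresses enolisation and reduction and adds to the cyclopentanone anti to the adjacent C3a side chain and the 1,3-related angular methyl, placing OH cis to the methyl.

**Step 10**
Reactants: 13
Product: 14, (3R,3aR,8aR)-3-hydroxy-6,8a-dimethyl-3-(propan-2-yl)-2,3,3a,5,8,8a-hexahydroazulen-4(1H)-one
Conditions: Dess–Martin periodinane, NaHCO3, CH2Cl2, 0 °C
Reagents that add atoms: none
Why: Only the secondary alcohol is oxidised, so both C4 epimers converge on one β-hydroxy ketone; the natural C3a configuration (side chain trans to isopropyl) should also be the thermodynamic one here.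

**Step 11**
Reactants: 14
Product: 15, jaeschkeanadiol, (3R,3aS,4S,8aR)-6,8a-dimethyl-3-(propan-2-yl)-1,2,3,3a,4,5,8,8a-octahydroazulene-3,4-diol
Conditions: Me4NBH(OAc)3, MeCN/AcOH, −30 → 0 °C
Reagents that add atoms: none
Why: Evans–Saksena reduction: the tertiary alkoxy-borohydride delivers hydride intramolecularly to the ketone face on the side of the C3 oxygen, giving the 1,3-anti diol with the 4-OH trans to the angular methyl.

**Step 12**
Reactants: 15; 16, 4-acetoxybenzoic acid
Product: 17, (3R,3aS,4S,8aR)-3-hydroxy-6,8a-dimethyl-3-(propan-2-yl)-1,2,3,3a,4,5,8,8a-octahydroazulen-4-yl 4-acetoxybenzoate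
Conditions: EDC·HCl, DMAP, CH2Cl2, rt
Reagents that add atoms: 4-acetoxybenzoic acid, CC(=O)Oc1ccc(cc1)C(=O)O
Why: Steglich esterification acylates the secondary alcohol only; the tertiary alcohol is inert.

**Step 13**
Reactants: 17
Product: 18, ferutinine
Conditions: NH4OAc, MeOH/H2O, rt (or pyrrolidine, CH2Cl2, 0 °C)
Reagents that add atoms: none
Why: Mild aminolysis cleaves the activated aryl acetate far faster than the hindered secondary benzoate.

## Compound list

1 | (S)-(−)-limonene | CC1=CC[C@H](CC1)C(C)=C | starting material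
2 | (3S)-6-oxo-3-(prop-1-en-2-yl)heptanal | O=CC[C@H](CCC(C)=O)C(C)=C | intermediate
3 | (5R)-2-methyl-5-(prop-1-en-2-yl)cyclopent-1-ene-1-carbaldehyde | O=CC1=C(C)CC[C@@H]1C(C)=C | intermediate
4 | allylmagnesium bromide | C=CC[Mg]Br | starting material
5 | (1S)-1-[(5R)-2-methyl-5-(prop-1-en-2-yl)cyclopent-1-en-1-yl]but-3-en-1-ol | C=CC[C@H](O)C1=C(C)CC[C@@H]1C(C)=C | intermediate
6 | (1S,2R,5S)-2-methyl-2-allyl-5-(prop-1-en-2-yl)cyclopentane-1-carbaldehyde | O=C[C@@H]1[C@@](C)(CC=C)CC[C@@H]1C(C)=C | intermediate
7 | 2-methylallylmagnesium chloride | CC(=C)C[Mg]Cl | starting material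
8 | 1-[(1S,2R,5S)-2-methyl-2-allyl-5-(prop-1-en-2-yl)cyclopentyl]-3-methylbut-3-en-1-ol (carbinol epimers) | CC(=C)CC(O)[C@@H]1[C@@](C)(CC=C)CC[C@@H]1C(C)=C | intermediate
9 | (3S,3aS,8aR)-6,8a-dimethyl-3-(prop-1-en-2-yl)-1,2,3,3a,4,5,8,8a-octahydroazulen-4-ol (C4 epimers) | CC1=CC[C@@]2(C)CC[C@H](C(C)=C)[C@@H]2C(O)C1 | intermediate
10 | (3aR,8aR)-6,8a-dimethyl-3-(propan-2-ylidene)-1,2,3,3a,4,5,8,8a-octahydroazulen-4-ol (C4 epimers) | CC1=CC[C@@]2(C)CCC(=C(C)C)[C@@H]2C(O)C1 | intermediate
11 | (3aS,8aR)-4-hydroxy-6,8a-dimethyl-2,3a,4,5,8,8a-hexahydroazulen-3(1H)-one (C4 epimers) | CC1=CC[C@@]2(C)CCC(=O)[C@@H]2C(O)C1 | intermediate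
12 | isopropylmagnesium chloride | CC(C)[Mg]Cl | starting material
13 | (3R,3aS,8aR)-6,8a-dimethyl-3-(propan-2-yl)-1,2,3,3a,4,5,8,8a-octahydroazulene-3,4-diol (C4 epimers) | CC1=CC[C@@]2(C)CC[C@@](O)(C(C)C)[C@@H]2C(O)C1 | intermediate
14 | (3R,3aR,8aR)-3-hydroxy-6,8a-dimethyl-3-(propan-2-yl)-2,3,3a,5,8,8a-hexahydroazulen-4(1H)-one | CC1=CC[C@@]2(C)CC[C@@](O)(C(C)C)[C@@H]2C(=O)C1 | intermediate
15 | jaeschkeanadiol, (3R,3aS,4S,8aR)-diol | CC1=CC[C@@]2(C)CC[C@@](O)(C(C)C)[C@@H]2[C@@H](O)C1 | intermediate
16 | 4-acetoxybenzoic acid | CC(=O)Oc1ccc(cc1)C(=O)O | starting material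
17 | jaeschkeanadiol 4-O-(4-acetoxybenzoate) | CC1=CC[C@@]2(C)CC[C@@](O)(C(C)C)[C@@H]2[C@@H](OC(=O)c2ccc(OC(C)=O)cc2)C1 | intermediate
18 | ferutinine | CC1=CC[C@@]2(C)CC[C@@](O)(C(C)C)[C@@H]2[C@@H](OC(=O)c2ccc(O)cc2)C1 | target

## Summary

Total steps: 13. Longest linear sequence: 13 (all other inputs are commercial).

Steps most likely to fail, each with a fallback that changes the approach:

1. **Step 4 (oxy-Cope and kinetic protonation).** Bond formation at a tetrasubstituted alkene terminus may be slow or diverted by retro-allylation, and the aldehyde can epimerise at C1 to the more stable, wrong isomer. Fallback: abandon the [3,3] route and make the quaternary centre by Hosomi–Sakurai conjugate allylation (allylTMS, TiCl4) of the enone obtained from 3 by methallyl addition and oxidation. This gives the methallyl ketone directly, which is then ring-closed by RCM.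

2. **Step 8 (selective ozonolysis).** Ozone discriminates only modestly between the tetrasubstituted exocyclic alkene and the trisubstituted ring alkene. Fallback: skip the isomerisation/ozonolysis pair and remove the isopropenyl group from 9 without ozone, by cobalt-catalysed Mukaiyama hydroperoxidation of the 1,1-disubstituted alkene followed by Criegee (Hock) rearrangement to the C3 acetate (retention), then hydrolysis and oxidation with the C4 hydroxyl protected.

3. **Step 9 (isopropyl addition).** Enolisation, β-hydride reduction, retro-aldol of the free β-hydroxy ketone, or poor facial selectivity could intervene. Fallback: keep the isopropylidene carbons of 10 and deliver the C3 oxygen intramolecularly: convert the C4 alcohol to its Boc carbonate, run a Bartlett iodocarbonate cyclisation (IBr) onto the tetrasubstituted alkene, remove iodine with Bu3SnH and hydrolyse the cyclic carbonate to the 3,4-diol.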